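## Retrosynthetic overview

1. Target 12 ⇒ C4–aryl bond: the C4 cation of flavan-3,4-diol 11 is captured by 2-methoxyresorcinol 10 anti to the 3-OH (last C–C bond).
2. 11 ⇒ (+)-fustin 9 ⇒ its tribenzyl ether 8 (C4=O reduction, debenzylation).
3. 8 ⇒ key cut C2–C3, the two oxygen-bearing carbons: benzylic sulfonium ylide 6 (a reversed-polarity, α-oxido-carbanion equivalent of the B-ring aldehyde carbon) adds to the CHO of aryl glyoxal 2; the trans-epoxide 7 is opened in the same flask by the A-ring phenoxide.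
4. 2 ⇐ acetophenone 1 (Riley oxidation); 6 ⇐ sulfonium salt 5 ⇐ benzylic alcohol 3 + C2-symmetric sulfide 4.
5. Ring order: the three benzene rings are bought; the only ring made is the pyranone C ring, in the key step (transient oxirane, then the pyran ring).

Assumption: (2R,5R)-2,5-dimethylthiolane 4 is taken as purchasable and as transferring the benzylidene group with the facial sense I recall for its epoxidation of simple aldehydes ((S,S)-type trans-epoxides); if the sense is reversed with the glyoxal, ent-4 is used with no other change.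

## Route

Step 1
Reactants: 1 1-[4-(benzyloxy)-2-hydroxyphenyl]ethan-1-one
Product: 2 2-[4-(benzyloxy)-2-hydroxyphenyl]-2-oxoacetaldehyde (handled as hydrate/cyclic hemiacetal, dried by toluene azeotrope before use)
Conditions: SeO2 (1.2 equiv), 1,4-dioxane–H2O (30:1), 100 °C; filter; toluene azeotrope
Reagents that add atoms: selenium dioxide, O=[Se]=O
Why: Riley oxidation converts the enolisable methyl of an aryl methyl ketone into the aldehyde (ene reaction, then [2,3]-shift at selenium) while the phenol and benzyl ether are inert; no stereocenter is formed.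

Step 2
Reactants: 3 [3,4-bis(benzyloxy)phenyl]methanol; 4 (2R,5R)-2,5-dimethylthiolane
Product: 5 (2R,5R)-1-[3,4-bis(benzyloxy)benzyl]-2,5-dimethylthiolan-1-ium tetrafluoroborate
Conditions: HBF4·OEt2 (1.05 equiv), 4 (1.2 equiv), CH2Cl2, 0 °C → rt; precipitate with Et2O
Reagents that add atoms: tetrafluoroboric acid (diethyl ether complex), [H+].F[B-](F)(F)F
Why: Acid-promoted SN1 S-alkylation: HBF4 ionises the electron-rich benzylic alcohol and the sulfide traps the cation as a crystalline sulfonium salt; the C2-symmetric sulfide keeps sulfur non-stereogenic, so no new stereocenter arises.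

Step 3
Reactants: 2 2-[4-(benzyloxy)-2-hydroxyphenyl]-2-oxoacetaldehyde; 5 (2R,5R)-1-[3,4-bis(benzyloxy)benzyl]-2,5-dimethylthiolan-1-ium tetrafluoroborate
Product: 8 (2R,3R)-7-(benzyloxy)-2-[3,4-bis(benzyloxy)phenyl]-3-hydroxy-2,3-dihydro-4H-chromen-4-one, via sulfonium ylide 6 (not isolated), via trans-epoxy ketone 7 (not isolated)
Conditions: 5 (1.2 equiv), KHMDS (2.05 equiv), THF, −78 °C → 0 °C, Ar; AcOH (1.1 equiv); recrystallise (EtOAc–hexane) to raise ee
Reagents that add atoms: none
Why: Proposed new method: KHMDS first makes the potassium phenoxide of 2 and then ylide 6, whose carbon (the future C2, an acceptor carbon by natural polarity) attacks the glyoxal CHO (the future C3) as a nucleophile, so two carbonyl-level carbons are joined with reversed polarity; anti-betaine collapse gives trans-(2R,3S)-epoxy ketone 7 with the ylide carbon configured by the chiral thiolane, and the ortho-phenoxide then opens the benzylic, p-alkoxy-activated epoxide carbon 6-endo with inversion (ylide carbon S → C2 R; aldehyde carbon retained → C3 R, 2,3-trans); the closest known chemistry is asymmetric Corey–Chaykovsky benzylidene transfer from chiral thiolanium salts to aldehydes, and the Algar–Flynn–Oyamada-type closure of 2'-oxidochalcone epoxides that lack a 6'-substituent.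

Step 4
Reactants: 8 (2R,3R)-7-(benzyloxy)-2-[3,4-bis(benzyloxy)phenyl]-3-hydroxy-2,3-dihydro-4H-chromen-4-one
Product: 9 (2R,3R)-2-(3,4-dihydroxyphenyl)-3,7-dihydroxy-2,3-dihydro-4H-chromen-4-one ((+)-fustin)
Conditions: H2 (1 atm), 10% Pd/C, EtOAc–MeOH, rt, short reaction time
Reagents that add atoms: none
Why: Catalytic hydrogenolysis cleaves the three aryl benzyl ethers while the aryl ketone, the secondary alcohol and the ring C2–O bond survive brief exposure; no stereocenter is touched.

Step 5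
Reactants: 9 (2R,3R)-2-(3,4-dihydroxyphenyl)-3,7-dihydroxy-2,3-dihydro-4H-chromen-4-one; 10 2-methoxybenzene-1,3-diol
Product: 12 (2R,3S,4R)-2-(3,4-dihydroxyphenyl)-4-(2,4-dihydroxy-3-methoxyphenyl)-3,4-dihydro-2H-chromene-3,7-diol, via flavan-3,4-diol 11 (not isolated)
Conditions: NaBH4, EtOH, 0 °C → rt, N2; then 10 (8 equiv), aq HCl to 0.1 M, rt; Sephadex LH-20 (EtOH)
Reagents that add atoms: none
Why: Known biomimetic flavan-3,4-diol condensation: NaBH4 reduces C4=O to diol 11, acid ionises the C4–OH to the 7-oxygen-stabilised benzylic cation, and the only activated position of 10 (C4, ortho/para to both OH) attacks in a Friedel–Crafts alkylation anti to the 3-OH, setting C4 as R (3,4-trans); the minor 3,4-cis isomer and excess 10 are removed on Sephadex.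

## Compound list

1 | 1-[4-(benzyloxy)-2-hydroxyphenyl]ethan-1-one | CC(=O)c1ccc(OCc2ccccc2)cc1O | starting material
2 | 2-[4-(benzyloxy)-2-hydroxyphenyl]-2-oxoacetaldehyde | O=CC(=O)c1ccc(OCc2ccccc2)cc1O | intermediate
3 | [3,4-bis(benzyloxy)phenyl]methanol | OCc1ccc(OCc2ccccc2)c(OCc2ccccc2)c1 | starting material
4 | (2R,5R)-2,5-dimethylthiolane | C[C@@H]1CC[C@@H](C)S1 | starting material
5 | (2R,5R)-1-[3,4-bis(benzyloxy)benzyl]-2,5-dimethylthiolan-1-ium tetrafluoroborate | C[C@@H]1CC[C@@H](C)[S+]1Cc1ccc(OCc2ccccc2)c(OCc2ccccc2)c1.F[B-](F)(F)F | intermediate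
6 | (2R,5R)-1-{[3,4-bis(benzyloxy)phenyl]methylide}-2,5-dimethylthiolan-1-ium (sulfonium ylide) | C[C@@H]1CC[C@@H](C)[S+]1[CH-]c1ccc(OCc2ccccc2)c(OCc2ccccc2)c1 | intermediate
7 | [4-(benzyloxy)-2-hydroxyphenyl]{(2R,3S)-3-[3,4-bis(benzyloxy)phenyl]oxiran-2-yl}methanone (present as its potassium phenoxide) | O=C(c1ccc(OCc2ccccc2)cc1O)[C@@H]1O[C@H]1c1ccc(OCc2ccccc2)c(OCc2ccccc2)c1 | intermediate
8 | (2R,3R)-7-(benzyloxy)-2-[3,4-bis(benzyloxy)phenyl]-3-hydroxy-2,3-dihydro-4H-chromen-4-one | O=C1c2ccc(OCc3ccccc3)cc2O[C@H](c2ccc(OCc3ccccc3)c(OCc3ccccc3)c2)[C@H]1O | intermediate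
9 | (2R,3R)-2-(3,4-dihydroxyphenyl)-3,7-dihydroxy-2,3-dihydro-4H-chromen-4-one ((+)-fustin) | O=C1c2ccc(O)cc2O[C@H](c2ccc(O)c(O)c2)[C@H]1O | intermediate
10 | 2-methoxybenzene-1,3-diol | COc1c(O)cccc1O | starting material
11 | (2R,3S,4R)-2-(3,4-dihydroxyphenyl)-3,4-dihydro-2H-chromene-3,4,7-triol ((+)-mollisacacidin) | O[C@@H]1c2ccc(O)cc2O[C@H](c2ccc(O)c(O)c2)[C@H]1O | intermediate
12 | (2R,3S,4R)-2-(3,4-dihydroxyphenyl)-4-(2,4-dihydroxy-3-methoxyphenyl)-3,4-dihydro-2H-chromene-3,7-diol | COc1c(O)ccc([C@@H]2c3ccc(O)cc3O[C@H](c3ccc(O)c(O)c3)[C@H]2O)c1O | target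

## Step count and risks

Total steps: 5. Longest linear sequence: 4 (steps 1, 3, 4, 5; step 2 is a one-step side branch).

Steps most likely to fail:

Step 3 (highest risk). The ylide addition to an α-keto aldehyde carrying a free phenoxide is unproven in yield, trans/cis ratio and ee. Side paths are α-attack of the phenoxide (benzofuranone-type product), glyoxal rearrangement and base-mediated racemisation of 8. The fallback drops the ylide chemistry and sets out from 1. MOM protection (MOMCl, iPr2NEt) gives 1-[4-(benzyloxy)-2-(methoxymethoxy)phenyl]ethan-1-one F1. Claisen–Schmidt condensation with commercial 3,4-bis(benzyloxy)benzaldehyde (KOH, EtOH) gives (E)-1-[4-(benzyloxy)-2-(methoxymethoxy)phenyl]-3-[3,4-bis(benzyloxy)phenyl]prop-2-en-1-one F2. Juliá–Colonna epoxidation (poly-L-leucine, urea–H2O2, DBU, THF) gives [4-(benzyloxy)-2-(methoxymethoxy)phenyl]{(2R,3S)-3-[3,4-bis(benzyloxy)phenyl]oxiran-2-yl}methanone F3. HCl in MeOH–THF then removes the MOM group and the freed phenol closes the ring at the benzylic epoxide carbon with inversion, coming back to the route at 8.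

Step 5. Unprotected 11 can self-condense to oligomers, 10 is a weaker nucleophile than resorcinol, and the 3,4-cis isomer forms alongside. The fallback sets out from 8, skips step 4, and couples on protected material under Lewis acid. NaBH4 (THF–EtOH) gives (2R,3S,4R)-7-(benzyloxy)-2-[3,4-bis(benzyloxy)phenyl]-3,4-dihydro-2H-chromene-3,4-diol F4. BF3·OEt2 in CH2Cl2–THF at −40 °C with 10 gives 4-{(2R,3S,4R)-7-(benzyloxy)-2-[3,4-bis(benzyloxy)phenyl]-3-hydroxy-3,4-dihydro-2H-chromen-4-yl}-2-methoxybenzene-1,3-diol F5. Hydrogenolysis (H2, Pd(OH)2/C, EtOAc–MeOH) then comes back to the route at 12.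

Step 1. SeO2 may over-oxidise the electron-rich o-hydroxyaryl ketone (arylglyoxylic acid, ring oxidation) and leave selenium residues. The fallback sets out from 1 and avoids selenium. Nitrosation (isoamyl nitrite, NaOEt, EtOH, 0 °C) gives (2E)-1-[4-(benzyloxy)-2-hydroxyphenyl]-2-(hydroxyimino)ethan-1-one F6. Transoximation with aqueous formaldehyde/HCl then comes back to the route at 2.

Further compounds
F1 | step 3 | 1-[4-(benzyloxy)-2-(methoxymethoxy)phenyl]ethan-1-one | CC(=O)c1ccc(OCc2ccccc2)cc1OCOC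
F2 | step 3 | (E)-1-[4-(benzyloxy)-2-(methoxymethoxy)phenyl]-3-[3,4-bis(benzyloxy)phenyl]prop-2-en-1-one | O=C(/C=C/c1ccc(OCc2ccccc2)c(OCc2ccccc2)c1)c1ccc(OCc2ccccc2)cc1OCOC
F3 | step 3 | [4-(benzyloxy)-2-(methoxymethoxy)phenyl]{(2R,3S)-3-[3,4-bis(benzyloxy)phenyl]oxiran-2-yl}methanone | O=C(c1ccc(OCc2ccccc2)cc1OCOC)[C@@H]1O[C@H]1c1ccc(OCc2ccccc2)c(OCc2ccccc2)c1
F4 | step 5 | (2R,3S,4R)-7-(benzyloxy)-2-[3,4-bis(benzyloxy)phenyl]-3,4-dihydro-2H-chromene-3,4-diol | O[C@@H]1c2ccc(OCc3ccccc3)cc2O[C@H](c2ccc(OCc3ccccc3)c(OCc3ccccc3)c2)[C@H]1O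
F5 | step 5 | 4-{(2R,3S,4R)-7-(benzyloxy)-2-[3,4-bis(benzyloxy)phenyl]-3-hydroxy-3,4-dihydro-2H-chromen-4-yl}-2-methoxybenzene-1,3-diol | COc1c(O)ccc([C@@H]2c3ccc(OCc4ccccc4)cc3O[C@H](c3ccc(OCc4ccccc4)c(OCc4ccccc4)c3)[C@H]2O)c1O
F6 | step 1 | (2E)-1-[4-(benzyloxy)-2-hydroxyphenyl]-2-(hydroxyimino)ethan-1-one | O=C(/C=N/O)c1ccc(OCc2ccccc2)cc1O
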